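**Strategy**

Ring A carries its C1 carboxyl group between the C2 methoxy and the C6 aryloxy substituents. That contiguous C6–O, C1–CO2H, C2–OMe array is what addition of an oxygen nucleophile and then a carbon electrophile across a 3-methoxyaryne produces, so the diaryl ether bond and the carboxyl bond are disconnected together. In the key step the potassium phenoxide of ring B attacks C6 of the aryne released from silylaryl triflate 11 and the C1 anion is carboxylated by CO2, both bonds forming in one flask. Triflate 11 already holds the C2 methoxy group and the (R)-1-methoxy-3-methylbutyl chain at C3; the ring B phenol 16 carries its aldehyde as a dioxolane and its second hydroxyl as an allyl ether.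

Key step: step 11

Numbering: ring A has C1 (carboxyl carbon), C2 (OMe), C3 (side chain), C6 (aryloxy). Ring B has C1' (ether carbon), C2' (CHO), C4' (CH3), C6' (OH).

Assumption: N-methoxy-N,3-dimethylbutanamide (5) is taken as a purchasable Weinreb amide.

Design notes:
- The ring B hydroxyl is carried as an allyl ether, not an acid-labile acetal-type ether. The dioxolane can then be made under acid catalysis, and the final unmasking needs only brief dilute acid, which the electron-rich benzylic methyl ether of ring A should tolerate.
- The silyl group is introduced before the stereocentre exists, so no alkyllithium meets the benzylic ether.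

**Route**

Step 1
Reactants: 1 4-bromo-3-methoxyphenol
Product: 2 4-bromo-3-methoxyphenyl N,N-diethylcarbamate
Conditions: Et2NCOCl, K2CO3, MeCN, reflux
Reagents that add atoms: N,N-diethylcarbamoyl chloride, CCN(CC)C(Cl)=O
Why: O-carbamoylation of the phenoxide is a routine acyl substitution and installs a base-stable group that protects the phenol and later directs metalation to the carbon between the two ring oxygens.

Step 2
Reactants: 2 4-bromo-3-methoxyphenyl N,N-diethylcarbamate
Product: 4 4-bromo-3-methoxy-2-(trimethylsilyl)phenyl N,N-diethylcarbamate, via C2-lithiated carbamate 3 (not isolated)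
Conditions: Me3SiCl, then LiN(i-Pr)2, THF, −78 °C (in situ quench)
Reagents that add atoms: chlorotrimethylsilane, C[Si](C)(C)Cl
Why: Directed ortho-metalation with in situ silyl trapping, in which the amide base does not exchange the bromide, removes the most acidic ring proton (flanked by the carbamate and methoxy oxygens), and the aryllithium is silylated as it forms, before anionic Fries rearrangement can set in.

Step 3
Reactants: 4 4-bromo-3-methoxy-2-(trimethylsilyl)phenyl N,N-diethylcarbamate; 5 N-methoxy-N,3-dimethylbutanamide
Product: 7 3-methoxy-4-(3-methylbutanoyl)-2-(trimethylsilyl)phenyl N,N-diethylcarbamate, via C4 aryllithium 6 (not isolated)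
Conditions: n-BuLi, THF, −78 °C; then 5, −78 → 0 °C; NH4Cl (aq)
Reagents that add atoms: none
Why: Bromine–lithium exchange is far faster than attack on the hindered diethylcarbamate at −78 °C, and the Weinreb ketone synthesis stops at the ketone because the N-methoxy chelate survives until work-up.

Step 4
Reactants: 7 3-methoxy-4-(3-methylbutanoyl)-2-(trimethylsilyl)phenyl N,N-diethylcarbamate
Product: 8 4-[(1R)-1-hydroxy-3-methylbutyl]-3-methoxy-2-(trimethylsilyl)phenyl N,N-diethylcarbamate
Conditions: (S)-Me-CBS oxazaborolidine (10 mol %), BH3·SMe2, THF, −20 °C; MeOH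
Reagents that add atoms: none
Why: Corey–Bakshi–Shibata reduction, in which the (S)-oxazaborolidine treats the aryl group as the large and the isobutyl group as the small substituent and delivers hydride to the face that should give the (R)-carbinol, as for aryl alkyl ketones generally, while the carbamate is inert to borane at this temperature.

Step 5
Reactants: 8 4-[(1R)-1-hydroxy-3-methylbutyl]-3-methoxy-2-(trimethylsilyl)phenyl N,N-diethylcarbamate
Product: 9 3-methoxy-4-[(1R)-1-methoxy-3-methylbutyl]-2-(trimethylsilyl)phenyl N,N-diethylcarbamate
Conditions: NaH, MeI, THF, 0 °C → rt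
Reagents that add atoms: iodomethane, CI
Why: Williamson etherification of the sodium alkoxide forms only the O–CH3 bond, so the C–O bond at the stereocentre is untouched and the (R) configuration is retained, and the carbamate and aryl silane are stable to NaH.

Step 6
Reactants: 9 3-methoxy-4-[(1R)-1-methoxy-3-methylbutyl]-2-(trimethylsilyl)phenyl N,N-diethylcarbamate
Product: 10 3-methoxy-4-[(1R)-1-methoxy-3-methylbutyl]-2-(trimethylsilyl)phenol
Conditions: LiAlH4, THF, 0 °C → reflux; KNaC4H4O6 (aq)
Reagents that add atoms: none
Why: Hydride reduction of the aryl carbamate releases the phenoxide and N,N-diethylmethylamine without acid or fluoride, so the aryl–silicon bond and the benzylic ether should survive, and the tartrate work-up avoids protodesilylation.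

Step 7
Reactants: 10 3-methoxy-4-[(1R)-1-methoxy-3-methylbutyl]-2-(trimethylsilyl)phenol
Product: 11 3-methoxy-4-[(1R)-1-methoxy-3-methylbutyl]-2-(trimethylsilyl)phenyl trifluoromethanesulfonate
Conditions: Tf2O, pyridine, CH2Cl2, 0 °C
Reagents that add atoms: trifluoromethanesulfonic anhydride, O=S(=O)(OS(=O)(=O)C(F)(F)F)C(F)(F)F
Why: O-triflation of an ortho-silyl phenol with Tf2O and pyridine is the standard final step towards 2-silylaryl triflate aryne precursors, and the cold basic medium does not ionise the benzylic ether.

Step 8
Reactants: 12 4-methylcatechol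
Product: 13 2,3-dihydroxy-5-methylbenzaldehyde
Conditions: MgCl2, Et3N, (CH2O)n, MeCN, reflux; 1 M HCl
Reagents that add atoms: paraformaldehyde (as formaldehyde), C=O
Why: Magnesium-mediated ortho-formylation of a phenol (Casnati–Skattebøl type) delivers formaldehyde only to a carbon ortho to a phenoxide and oxidises the resulting salicyl alcohol with a second formaldehyde, and of the two free ortho carbons the one next to the methyl group is hindered, so the 5-methyl isomer should prevail.

Step 9
Reactants: 13 2,3-dihydroxy-5-methylbenzaldehyde
Product: 15 2-hydroxy-5-methyl-3-(prop-2-en-1-yloxy)benzaldehyde, via disodium dianion 14 (not isolated)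
Conditions: NaH (2.2 equiv), DMSO, rt; CH2=CHCH2Br (1.0 equiv); dilute HCl
Reagents that add atoms: allyl bromide, C=CCBr
Why: Regioselective O-alkylation of the dianion, a known selectivity of 2,3-dihydroxybenzaldehydes, in which the phenoxide next to the formyl group is conjugated and chelated and so the single equivalent of allyl bromide reacts at the more nucleophilic remote phenoxide.

Step 10
Reactants: 15 2-hydroxy-5-methyl-3-(prop-2-en-1-yloxy)benzaldehyde
Product: 16 2-(1,3-dioxolan-2-yl)-4-methyl-6-(prop-2-en-1-yloxy)phenol
Conditions: HOCH2CH2OH, TsOH·H2O (cat.), toluene, reflux (Dean–Stark); Et3N-treated silica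
Reagents that add atoms: ethylene glycol, OCCO
Why: Acid-catalysed acetalisation driven by azeotropic removal of water, to which the allyl ether is inert (well below its Claisen temperature) and in which the free phenol does not interfere.

Step 11
Reactants: 11 3-methoxy-4-[(1R)-1-methoxy-3-methylbutyl]-2-(trimethylsilyl)phenyl trifluoromethanesulfonate; 16 2-(1,3-dioxolan-2-yl)-4-methyl-6-(prop-2-en-1-yloxy)phenol; 17 carbon dioxide
Product: 21 6-[2-(1,3-dioxolan-2-yl)-4-methyl-6-(prop-2-en-1-yloxy)phenoxy]-2-methoxy-3-[(1R)-1-methoxy-3-methylbutyl]benzoic acid, via potassium phenoxide 18 (not isolated), via aryne 19 (not isolated), via aryl potassium adduct 20 (not isolated)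
Conditions: 16, KH, 18-crown-6, THF, 0 °C; then CO2 (1 atm), KF, slow addition of 11, 0 °C → rt; cold dilute HCl to pH 4
Reagents that add atoms: none
Why: Proposed new method: fluoride attacks silicon in 11 and triflate leaves to give aryne 19; phenoxide 18, made beforehand with KH so that no O–H remains, adds through oxygen to C6, the aryne terminus remote from the methoxy group, and the resulting C1 carbanion 20, stabilised inductively by the adjacent C2 oxygen, is captured by dissolved CO2 to give the carboxylate. The closest known reaction types are the three-component coupling of arynes, amines and CO2 to anthranilic acids and the fluoride-mediated O-arylation of phenols by silylaryl triflates; the new element is carboxylation of the aryl anion left behind by a phenoxide. No ring closes and no stereocentre is formed, the (R) benzylic ether being a remote spectator. Regioselectivity for C6 is required and is secured by the C2 methoxy group, which polarises the aryne, while O-arylation in preference to C-arylation is secured because both ortho positions and the para position of 18 are substituted. Carboxylation in preference to protonation is required and is secured by THF in place of acetonitrile, by the absence of acidic protons in 16 (allyl ether, dioxolane) and by CO2 being present before the anion forms, reversible carbonate formation from 18 leaving free phenoxide available. The dioxolane is essential because a free formyl group would trap the C1 anion intramolecularly as a xanthenol, and slow addition of 11 keeps the aryne concentration low so that the product carboxylate does not compete as a nucleophile.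

Step 12
Reactants: 21 6-[2-(1,3-dioxolan-2-yl)-4-methyl-6-(prop-2-en-1-yloxy)phenoxy]-2-methoxy-3-[(1R)-1-methoxy-3-methylbutyl]benzoic acid
Product: 23 6-(2-formyl-6-hydroxy-4-methylphenoxy)-2-methoxy-3-[(1R)-1-methoxy-3-methylbutyl]benzoic acid (target), via deallylated dioxolane acid 22 (not isolated)
Conditions: Pd(PPh3)4 (5 mol %), morpholine, THF, rt; then 1 M HCl (aq), rt
Reagents that add atoms: water, O
Why: Tsuji–Trost deallylation by zerovalent palladium with morpholine as allyl acceptor frees the ring B phenol under neutral conditions, and the subsequent acidification hydrolyses the dioxolane under conditions too mild to ionise the benzylic methyl ether, so the (R) centre should be preserved.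

**Compound list**

1 | 4-bromo-3-methoxyphenol | COc1cc(O)ccc1Br | starting material
2 | 4-bromo-3-methoxyphenyl N,N-diethylcarbamate | CCN(CC)C(=O)Oc1ccc(Br)c(OC)c1 | intermediate
3 | 4-bromo-2-lithio-3-methoxyphenyl N,N-diethylcarbamate | CCN(CC)C(=O)Oc1ccc(Br)c(OC)c1[Li] | intermediate
4 | 4-bromo-3-methoxy-2-(trimethylsilyl)phenyl N,N-diethylcarbamate | CCN(CC)C(=O)Oc1ccc(Br)c(OC)c1[Si](C)(C)C | intermediate
5 | N-methoxy-N,3-dimethylbutanamide | CC(C)CC(=O)N(C)OC | starting material
6 | 4-lithio-3-methoxy-2-(trimethylsilyl)phenyl N,N-diethylcarbamate | CCN(CC)C(=O)Oc1ccc([Li])c(OC)c1[Si](C)(C)C | intermediate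
7 | 3-methoxy-4-(3-methylbutanoyl)-2-(trimethylsilyl)phenyl N,N-diethylcarbamate | CCN(CC)C(=O)Oc1ccc(C(=O)CC(C)C)c(OC)c1[Si](C)(C)C | intermediate
8 | 4-[(1R)-1-hydroxy-3-methylbutyl]-3-methoxy-2-(trimethylsilyl)phenyl N,N-diethylcarbamate | CCN(CC)C(=O)Oc1ccc([C@@H](CC(C)C)O)c(OC)c1[Si](C)(C)C | intermediate
9 | 3-methoxy-4-[(1R)-1-methoxy-3-methylbutyl]-2-(trimethylsilyl)phenyl N,N-diethylcarbamate | CCN(CC)C(=O)Oc1ccc([C@@H](CC(C)C)OC)c(OC)c1[Si](C)(C)C | intermediate
10 | 3-methoxy-4-[(1R)-1-methoxy-3-methylbutyl]-2-(trimethylsilyl)phenol | COc1c([C@@H](CC(C)C)OC)ccc(O)c1[Si](C)(C)C | intermediate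
11 | 3-methoxy-4-[(1R)-1-methoxy-3-methylbutyl]-2-(trimethylsilyl)phenyl trifluoromethanesulfonate | COc1c([C@@H](CC(C)C)OC)ccc(OS(=O)(=O)C(F)(F)F)c1[Si](C)(C)C | intermediate
12 | 4-methylcatechol | Cc1ccc(O)c(O)c1 | starting material
13 | 2,3-dihydroxy-5-methylbenzaldehyde | Cc1cc(O)c(O)c(C=O)c1 | intermediate
14 | disodium 3-formyl-5-methylbenzene-1,2-diolate | Cc1cc([O-])c([O-])c(C=O)c1.[Na+].[Na+] | intermediate
15 | 2-hydroxy-5-methyl-3-(prop-2-en-1-yloxy)benzaldehyde | Cc1cc(OCC=C)c(O)c(C=O)c1 | intermediate
16 | 2-(1,3-dioxolan-2-yl)-4-methyl-6-(prop-2-en-1-yloxy)phenol | Cc1cc(OCC=C)c(O)c(c1)C1OCCO1 | intermediate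
17 | carbon dioxide | O=C=O | starting material
18 | potassium 2-(1,3-dioxolan-2-yl)-4-methyl-6-(prop-2-en-1-yloxy)phenolate | Cc1cc(OCC=C)c([O-])c(c1)C1OCCO1.[K+] | intermediate
19 | 3-methoxy-4-[(1R)-1-methoxy-3-methylbutyl]benzyne (1,2-didehydrobenzene) | COC1=C([C@@H](CC(C)C)OC)C=CC#C1 | intermediate
20 | {2-[2-(1,3-dioxolan-2-yl)-4-methyl-6-(prop-2-en-1-yloxy)phenoxy]-6-methoxy-5-[(1R)-1-methoxy-3-methylbutyl]phenyl}potassium | COc1c([C@@H](CC(C)C)OC)ccc(Oc2c(OCC=C)cc(C)cc2C2OCCO2)c1[K] | intermediate
21 | 6-[2-(1,3-dioxolan-2-yl)-4-methyl-6-(prop-2-en-1-yloxy)phenoxy]-2-methoxy-3-[(1R)-1-methoxy-3-methylbutyl]benzoic acid | COc1c([C@@H](CC(C)C)OC)ccc(Oc2c(OCC=C)cc(C)cc2C2OCCO2)c1C(=O)O | intermediate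
22 | 6-[2-(1,3-dioxolan-2-yl)-6-hydroxy-4-methylphenoxy]-2-methoxy-3-[(1R)-1-methoxy-3-methylbutyl]benzoic acid | COc1c([C@@H](CC(C)C)OC)ccc(Oc2c(O)cc(C)cc2C2OCCO2)c1C(=O)O | intermediate
23 | 6-(2-formyl-6-hydroxy-4-methylphenoxy)-2-methoxy-3-[(1R)-1-methoxy-3-methylbutyl]benzoic acid | COc1c([C@@H](CC(C)C)OC)ccc(Oc2c(O)cc(C)cc2C=O)c1C(=O)O | target

**Step count**

Total step count: 12. Longest linear sequence: 9 steps (steps 1–7, 11, 12).

**Steps most likely to fail**

1. Step 11. Carboxylation may fail because the C1 aryl anion is protonated by adventitious proton sources, or because the phenoxide is held back as its carbonate under CO2. The fallback uses known chemistry in two operations and sets out from 11 and 16. CsF in MeCN at room temperature, the established aryne O-arylation of phenols in which the aryl anion is protonated, should give the diaryl ether 2-[2-{3-methoxy-4-[(1R)-1-methoxy-3-methylbutyl]phenoxy}-5-methyl-3-(prop-2-en-1-yloxy)phenyl]-1,3-dioxolane F1 with the same C6 regiochemistry. Directed ortho-lithiation of F1 at C1, the position between the methoxy and aryloxy oxygens, with n-BuLi and TMEDA in THF at −78 to −40 °C (short contact to spare the allyl ether), followed by CO2, comes back to the route at 21.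

2. Step 2. Silylation at C2 may be eroded by competing deprotonation next to bromine (followed by loss of lithium bromide) or by a second silylation. The fallback defers the silylation until the bromide is gone and sets out from 2. Bromine–lithium exchange with n-BuLi at −78 °C and acylation with 5 should give 3-methoxy-4-(3-methylbutanoyl)phenyl N,N-diethylcarbamate F2. Reduction with the (S)-Me-CBS oxazaborolidine and BH3·SMe2 should give 4-[(1R)-1-hydroxy-3-methylbutyl]-3-methoxyphenyl N,N-diethylcarbamate F3. NaH and MeI should give 3-methoxy-4-[(1R)-1-methoxy-3-methylbutyl]phenyl N,N-diethylcarbamate F4. Classical carbamate-directed ortho-metalation of F4 with s-BuLi and TMEDA in THF at −78 °C, at the position flanked by both oxygens, and Me3SiCl quench comes back to the route at 9.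

3. Step 8. Formylation may stall through chelation of magnesium by the catechol, or attack next to the methyl group may compete. The fallback replaces electrophilic formylation by directed lithiation and sets out from 12. MOMCl and i-Pr2NEt should give 1,2-bis(methoxymethoxy)-4-methylbenzene F5. Lithiation with n-BuLi and TMEDA ortho to a methoxymethoxy group at the unhindered ring position, then DMF, should give 2,3-bis(methoxymethoxy)-5-methylbenzaldehyde F6. HCl in MeOH removes both acetal ethers and comes back to the route at 13.

**Further compounds**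

F1 | step 11 | 2-[2-{3-methoxy-4-[(1R)-1-methoxy-3-methylbutyl]phenoxy}-5-methyl-3-(prop-2-en-1-yloxy)phenyl]-1,3-dioxolane | COc1cc(Oc2c(OCC=C)cc(C)cc2C2OCCO2)ccc1[C@@H](CC(C)C)OC
F2 | step 2 | 3-methoxy-4-(3-methylbutanoyl)phenyl N,N-diethylcarbamate | CCN(CC)C(=O)Oc1ccc(C(=O)CC(C)C)c(OC)c1
F3 | step 2 | 4-[(1R)-1-hydroxy-3-methylbutyl]-3-methoxyphenyl N,N-diethylcarbamate | CCN(CC)C(=O)Oc1ccc([C@@H](CC(C)C)O)c(OC)c1
F4 | step 2 | 3-methoxy-4-[(1R)-1-methoxy-3-methylbutyl]phenyl N,N-diethylcarbamate | CCN(CC)C(=O)Oc1ccc([C@@H](CC(C)C)OC)c(OC)c1
F5 | step 8 | 1,2-bis(methoxymethoxy)-4-methylbenzene | Cc1ccc(OCOC)c(OCOC)c1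
F6 | step 8 | 2,3-bis(methoxymethoxy)-5-methylbenzaldehyde | Cc1cc(OCOC)c(OCOC)c(C=O)c1
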